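**Plan** (eudesmane numbering: ring A = C1–C5, C10; ring B = C5–C10; side chain C11–C13 on C7; C14 on C10; C15 on C4)

1. Retrosynthesis first removes the three esters: the C3 propionate, the C8 acetate, and the C12 methyl ester (traced to an isopropenyl group by allylic oxidation). This leaves the 8-ketal of 8-oxo-α-cyperone, 13.
2. Ring A is a reduced 4-methylcyclohex-2-enone. The C3 oxygen is allylic to the tetrasubstituted C4=C5 bond and 1,5 to C5 through C2–C1–C10, and C10 is the α-carbon of a ring-B carbonyl at C5. This is cut at C4=C5 (aldol condensation) and C1–C10 (Michael addition), i.e. one Robinson annulation of ring-B ketone 6 with ethyl vinyl ketone.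
3. Ring B carries oxygen at C5 and C8 in a para (hydroquinone) relationship. It is cut at C7–C11 back to quinone monoketal 3, made from 4-methoxy-2-methylphenol.
4. Forward: ring B first (dearomatization, Rh-catalysed conjugate isopropenylation, conjugate reduction); ring A closed last in one telescoped annulation; then C8 reduction and acetylation, oxidation of the isopropenyl methyl to the methyl ester, C3 reduction and propionylation.
5. Stereochemistry: C7 from the Rh–BINAP catalyst; quaternary C10 from the (R)-1-phenylethylamine auxiliary; C8 from equatorial hydride delivery opposite the syn-axial C10 methyl; C3 from axial hydride delivery to the enone.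

Key step: step 5

**Step 1**
Reactants: 1 4-methoxy-2-methylphenol
Product: 2 4,4-dimethoxy-2-methylcyclohexa-2,5-dien-1-one
Conditions: PhI(OAc)2, MeOH, 0 °C to rt
Reagents that add atoms: methanol (CO)
Why: Hypervalent-iodine oxidative dearomatization of a para-alkoxyphenol in methanol should give the quinone monoketal, which fixes the para C5/C8 oxygenation of ring B and differentiates the two carbonyl carbons.

**Step 2**
Reactants: 2 4,4-dimethoxy-2-methylcyclohexa-2,5-dien-1-one
Product: 3 7-methyl-1,4-dioxaspiro[4.5]deca-6,9-dien-8-one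
Conditions: HOCH2CH2OH, BF3·OEt2 (cat.), DME, 0 °C to rt
Reagents that add atoms: ethylene glycol (OCCO)
Why: Acid-catalysed transketalization through the oxocarbenium ion should exchange the very labile dimethyl ketal for the dioxolane, which is needed to survive the mildly acidic imine hydrolysis in step 5.

**Step 3**
Reactants: 3 7-methyl-1,4-dioxaspiro[4.5]deca-6,9-dien-8-one, 4 potassium isopropenyltrifluoroborate
Product: 5 (10R)-7-methyl-10-(prop-1-en-2-yl)-1,4-dioxaspiro[4.5]dec-6-en-8-one
Conditions: [Rh(cod)2]BF4 (3 mol%), (R)-BINAP (3.3 mol%), Et3N, PhMe/H2O, 60 °C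
Reagents that add atoms: none
Why: Rh-catalysed asymmetric conjugate addition (Hayashi–Miyaura type) of an alkenyltrifluoroborate should occur only at the unsubstituted enone (the α-methyl enone is far less reactive); the new C7 stereocenter is set by enone insertion into the Rh–alkenyl bond on the face dictated by the ligand, (R)-BINAP being chosen by analogy with the (S)-BINAP to (S)-3-substituted cyclohexanone correlation.

**Step 4**
Reactants: 5 (10R)-7-methyl-10-(prop-1-en-2-yl)-1,4-dioxaspiro[4.5]dec-6-en-8-one
Product: 6 (10R)-7-methyl-10-(prop-1-en-2-yl)-1,4-dioxaspiro[4.5]decan-8-one (mixture of epimers at the methyl-bearing carbon)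
Conditions: L-Selectride, THF, −78 °C; then sat. aq NH4Cl
Reagents that add atoms: none
Why: Selectride conjugate (1,4-) reduction of a β-unsubstituted α-methylcyclohexenone, as with carvone, should give the saturated ketone without touching the isopropenyl group or the ketal; the epimer mixture at the future C10 is of no consequence because that carbon becomes the enamine carbon in step 5.

**Step 5**
Reactants: 6 (10R)-7-methyl-10-(prop-1-en-2-yl)-1,4-dioxaspiro[4.5]decan-8-one, 7 (R)-1-phenylethylamine, 8 ethyl vinyl ketone
Product: 13 (7R,10R)-8,8-(ethylenedioxy)eudesma-4,11-dien-3-one, via imine 9 (not isolated), via Michael adduct imine 10 (not isolated), via diketone 11 (not isolated), via ketol 12 (not isolated)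
Conditions: (R)-PhCH(Me)NH2, 4 Å MS, PhMe, 60 °C; EVK, THF, 40 °C; AcOH/NaOAc aq (pH 5), rt; then NaOMe, MeOH, 60 °C (telescoped, no intermediate purified)
Reagents that add atoms: none
Why: This is an auxiliary-directed Robinson annulation: imine 9 reacts through its more substituted secondary enamine tautomer with ethyl vinyl ketone in a chair-like aza-ene transition state with internal N–H transfer to form C1–C10, and after buffered hydrolysis the ethyl ketone enolate (C4) adds to the C5 carbonyl and ketol 12 loses water by E1cB to give the conjugated C4=C5 enone. The closest known reaction type is the chiral-imine Robinson annulation of 2-methylcyclohexanones such as dihydrocarvone with alkyl vinyl ketones. Ring A closes in a 6-(enolendo)-exo-trig aldol addition, and the reversible basic conditions should funnel any bridged ketol to the fused enone. The only new stereocenter, quaternary C10, is controlled by the (R)-1-phenylethyl group, whose phenyl ring shields one enamine face so that the acceptor enters anti to the C7 isopropenyl group and the methyl ends up cis to it; C7 is β to the carbonyl and cannot epimerize. The step needs C10-over-C6 regioselectivity, secured by the concerted proton transfer that only the tetrasubstituted enamine tautomer allows, and π-facial selectivity, secured by the auxiliary and not by the ring, because the dioxolane oxygen syn-axial to C10 hinders both chair-like approaches alike. The dioxolane is used because it should survive the pH 5 imine hydrolysis that a dimethyl ketal would not.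

**Step 6**
Reactants: 13 (7R,10R)-8,8-(ethylenedioxy)eudesma-4,11-dien-3-one
Product: 14 (7R,10R)-eudesma-4,11-diene-3,8-dione
Conditions: PPTS, acetone/H2O, 50 °C
Reagents that add atoms: water (O)
Why: Acid-catalysed ketal hydrolysis is done at the stage where the only other functions are an enone and an isopropenyl group; the resulting β,γ-unsaturated ketone is of the isopulegone type, which tolerates mild acid, and C7 remains in its equatorial (thermodynamic) configuration.

**Step 7**
Reactants: 14 (7R,10R)-eudesma-4,11-diene-3,8-dione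
Product: 15 (7R,8R,10R)-8-hydroxyeudesma-4,11-dien-3-one (8β-OH, axial)
Conditions: L-Selectride (1.05 equiv), THF, −78 °C; then sat. aq NH4Cl
Reagents that add atoms: none
Why: Chemo- and stereoselective hydride reduction: the saturated C8 ketone should react faster than the conjugated, α-methyl-substituted C3 enone (as in selective reductions of Wieland–Miescher-type diketones), and the bulky hydride attacks along the equatorial α trajectory because the axial β trajectory is blocked by the syn-axial C10 methyl, giving the axial 8β-alcohol cis to the C7 side chain (cf. isopulegone to neoisopulegol).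

**Step 8**
Reactants: 15 (7R,8R,10R)-8-hydroxyeudesma-4,11-dien-3-one
Product: 16 (7R,8R,10R)-8-acetoxyeudesma-4,11-dien-3-one
Conditions: Ac2O, pyridine, DMAP (cat.), CH2Cl2, rt to 40 °C
Reagents that add atoms: acetic anhydride (CC(=O)OC(C)=O)
Why: DMAP-catalysed acylation should acetylate the hindered axial alcohol; placing the acetate now prevents any later lactonization of C8–OH onto the C12 ester.

**Step 9**
Reactants: 16 (7R,8R,10R)-8-acetoxyeudesma-4,11-dien-3-one
Product: 17 (7R,8R,10R)-8-acetoxy-12-hydroxyeudesma-4,11(13)-dien-3-one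
Conditions: SeO2 (0.3 equiv), t-BuOOH, CH2Cl2, rt
Reagents that add atoms: selenium dioxide (O=[Se]=O, catalytic oxygen carrier); tert-butyl hydroperoxide (CC(C)(C)OO)
Why: SeO2-catalysed allylic oxidation (ene reaction, then [2,3]-sigmatropic shift) should hydroxylate the methyl of the 1,1-disubstituted isopropenyl group; it is placed here because the only other alkene is the electron-poor enone, whereas the later electron-rich C4=C5 allylic system would compete.

**Step 10**
Reactants: 17 (7R,8R,10R)-8-acetoxy-12-hydroxyeudesma-4,11(13)-dien-3-one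
Product: 18 (7R,8R,10R)-8-acetoxy-3-oxoeudesma-4,11(13)-dien-12-al
Conditions: activated MnO2, CH2Cl2, rt
Reagents that add atoms: none
Why: MnO2 oxidation of a primary allylic alcohol should give the 2-substituted acrolein and also converges any aldehyde already formed in step 9.

**Step 11**
Reactants: 18 (7R,8R,10R)-8-acetoxy-3-oxoeudesma-4,11(13)-dien-12-al
Product: 19 (7R,8R,10R)-8-acetoxy-3-oxoeudesma-4,11(13)-dien-12-oic acid
Conditions: NaClO2, NaH2PO4, 2-methyl-2-butene, t-BuOH/H2O, 0 °C to rt
Reagents that add atoms: sodium chlorite ([Na+].[O-]Cl=O)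
Why: Pinnick oxidation converts enals to acrylic acids without touching the enone, the acetate or the alkene geometry, the scavenger removing the hypochlorite formed.

**Step 12**
Reactants: 19 (7R,8R,10R)-8-acetoxy-3-oxoeudesma-4,11(13)-dien-12-oic acid
Product: 20 methyl (7R,8R,10R)-8-acetoxy-3-oxoeudesma-4,11(13)-dien-12-oate
Conditions: MeI, K2CO3, DMF, rt
Reagents that add atoms: iodomethane (CI)
Why: SN2 O-alkylation of the carboxylate gives the methyl ester under conditions free of methanol (the acetate is safe) and avoids dipolar cycloaddition of a diazoalkane to the acrylate.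

**Step 13**
Reactants: 20 methyl (7R,8R,10R)-8-acetoxy-3-oxoeudesma-4,11(13)-dien-12-oate
Product: 21 methyl (3S,7R,8R,10R)-8-acetoxy-3-hydroxyeudesma-4,11(13)-dien-12-oate (3β-OH)
Conditions: NaBH4, CeCl3·7H2O, MeOH, −78 to −20 °C
Reagents that add atoms: none
Why: Luche 1,2-reduction of the enone should leave the acrylate and acetate intact; hydride is delivered axially from the α face of the ring-A half-chair, giving the pseudo-equatorial 3β-alcohol as with 4-en-3-one steroids.

**Step 14**
Reactants: 21 methyl (3S,7R,8R,10R)-8-acetoxy-3-hydroxyeudesma-4,11(13)-dien-12-oate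
Product: 22 methyl (3S,7R,8R,10R)-8-acetoxy-3-(propanoyloxy)eudesma-4,11(13)-dien-12-oate (target)
Conditions: (EtCO)2O, Et3N, DMAP (cat.), CH2Cl2, 0 °C to rt
Reagents that add atoms: propionic anhydride (CCC(=O)OC(=O)CC)
Why: DMAP-catalysed acylation of the secondary allylic alcohol with retention at C3 should give the target.

**Compound list**

1 | 4-methoxy-2-methylphenol | COc1ccc(O)c(C)c1 | starting material
2 | 4,4-dimethoxy-2-methylcyclohexa-2,5-dien-1-one | CC1=CC(OC)(OC)C=CC1=O | intermediate
3 | 7-methyl-1,4-dioxaspiro[4.5]deca-6,9-dien-8-one | CC1=CC2(OCCO2)C=CC1=O | intermediate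
4 | potassium isopropenyltrifluoroborate | C=C(C)[B-](F)(F)F.[K+] | starting material
5 | (10R)-7-methyl-10-(prop-1-en-2-yl)-1,4-dioxaspiro[4.5]dec-6-en-8-one | C=C(C)[C@H]1CC(=O)C(C)=CC12OCCO2 | intermediate
6 | (10R)-7-methyl-10-(prop-1-en-2-yl)-1,4-dioxaspiro[4.5]decan-8-one (epimer mixture at C7 of the spiro numbering) | C=C(C)[C@H]1CC(=O)C(C)CC12OCCO2 | intermediate
7 | (R)-1-phenylethylamine | C[C@@H](N)c1ccccc1 | starting material
8 | ethyl vinyl ketone (pent-1-en-3-one) | C=CC(=O)CC | starting material
9 | N-[(1R)-1-phenylethyl] ketimine of 6 (not isolated) | C=C(C)[C@H]1CC(=N[C@H](C)c3ccccc3)C(C)CC12OCCO2 | intermediate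
10 | N-[(1R)-1-phenylethyl] ketimine of diketone 11, Michael adduct (not isolated) | C=C(C)[C@H]1CC(=N[C@H](C)c3ccccc3)[C@](C)(CCC(=O)CC)CC12OCCO2 | intermediate
11 | (7R,10R)-7-methyl-7-(3-oxopentyl)-10-(prop-1-en-2-yl)-1,4-dioxaspiro[4.5]decan-8-one (not isolated) | C=C(C)[C@H]1CC(=O)[C@](C)(CCC(=O)CC)CC12OCCO2 | intermediate
12 | (7R,10R)-8,8-(ethylenedioxy)-5-hydroxyeudesm-11-en-3-one, aldol ketol, C4/C5 configuration undefined (not isolated) | C=C(C)[C@H]1CC2(O)C(C)C(=O)CC[C@]2(C)CC13OCCO3 | intermediate
13 | (7R,10R)-8,8-(ethylenedioxy)eudesma-4,11-dien-3-one | C=C(C)[C@H]1CC2=C(C)C(=O)CC[C@]2(C)CC13OCCO3 | intermediate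
14 | (7R,10R)-eudesma-4,11-diene-3,8-dione | C=C(C)[C@H]1CC2=C(C)C(=O)CC[C@]2(C)CC1=O | intermediate
15 | (7R,8R,10R)-8-hydroxyeudesma-4,11-dien-3-one (8β-OH) | C=C(C)[C@H]1CC2=C(C)C(=O)CC[C@]2(C)C[C@H]1O | intermediate
16 | (7R,8R,10R)-8-acetoxyeudesma-4,11-dien-3-one | C=C(C)[C@H]1CC2=C(C)C(=O)CC[C@]2(C)C[C@H]1OC(C)=O | intermediate
17 | (7R,8R,10R)-8-acetoxy-12-hydroxyeudesma-4,11(13)-dien-3-one | C=C(CO)[C@H]1CC2=C(C)C(=O)CC[C@]2(C)C[C@H]1OC(C)=O | intermediate
18 | (7R,8R,10R)-8-acetoxy-3-oxoeudesma-4,11(13)-dien-12-al | C=C(C=O)[C@H]1CC2=C(C)C(=O)CC[C@]2(C)C[C@H]1OC(C)=O | intermediate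
19 | (7R,8R,10R)-8-acetoxy-3-oxoeudesma-4,11(13)-dien-12-oic acid | C=C(C(=O)O)[C@H]1CC2=C(C)C(=O)CC[C@]2(C)C[C@H]1OC(C)=O | intermediate
20 | methyl (7R,8R,10R)-8-acetoxy-3-oxoeudesma-4,11(13)-dien-12-oate | C=C(C(=O)OC)[C@H]1CC2=C(C)C(=O)CC[C@]2(C)C[C@H]1OC(C)=O | intermediate
21 | methyl (3S,7R,8R,10R)-8-acetoxy-3-hydroxyeudesma-4,11(13)-dien-12-oate | C=C(C(=O)OC)[C@H]1CC2=C(C)[C@@H](O)CC[C@]2(C)C[C@H]1OC(C)=O | intermediate
22 | methyl (3S,7R,8R,10R)-8-acetoxy-3-(propanoyloxy)eudesma-4,11(13)-dien-12-oate | C=C(C(=O)OC)[C@H]1CC2=C(C)[C@@H](OC(=O)CC)CC[C@]2(C)C[C@H]1OC(C)=O | target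

**Step count and risks**

Total step count: 14. Longest linear sequence: 14 steps (1 to 22).

Steps most likely to fail:

Risk 1, step 5 (key step). The failure mode is erosion of π-facial control at C10 if the auxiliary and the ring substituents oppose each other, or a sluggish aza-ene addition at the hindered tetrasubstituted enamine. The fallback sets C10 by catalyst control and sets out from 5. Compound 5 is reduced with L-Selectride as in step 4, and the regiodefined lithium enolate is O-acylated with allyl chloroformate to the allyl enol carbonate F1. Pd-catalysed decarboxylative asymmetric allylic alkylation (Tsuji allylation, Pd2(dba)3 with the t-Bu-PHOX enantiomer matched to the required C10 configuration) should give the α-allyl-α-methyl ketone F2. Aldehyde-selective (anti-Markovnikov, nitrite-modified) Wacker oxidation of the monosubstituted allyl alkene, to which the 1,1-disubstituted isopropenyl group is inert, gives the aldehyde F3. EtMgBr at −78 °C adds to the aldehyde in preference to the hindered α-quaternary ketone to give the secondary alcohol F4. Dess–Martin oxidation then gives diketone 11, where the route is rejoined; 11 is cyclized with NaOMe/MeOH as in step 5 to 13.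

Risk 2, step 7. The failure mode is loss of chemoselectivity, i.e. competing 1,2-addition of hydride to the C3 enone carbonyl. The fallback moves the selectivity from the reduction to an oxidation and sets out from 14. Both carbonyl groups are reduced with excess L-Selectride (C8 still forms by equatorial attack) to the eudesma-4,11-diene-3,8β-diol F5. Activated MnO2, which oxidizes only the allylic C3 carbinol, returns it to the enone, and the route is rejoined at 15.

Risk 3, step 9. The failure mode is unselective or incomplete allylic oxidation: abstraction of the tertiary C7–H, attack at the enone C2/C6 positions, or over-oxidation. The fallback sets out from 16. Ene-type chlorination with HOCl generated from Ca(OCl)2 and CO2 in CH2Cl2/H2O, which spares the electron-poor enone, gives the 12-chloro-eudesma-4,11(13)-diene (allylic chloride) F6. Kornblum oxidation (DMSO, NaHCO3) converts it to the enal, and the route is rejoined at 18.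

**Further compounds**

F1 | step 5 | allyl (10R)-7-methyl-10-(prop-1-en-2-yl)-1,4-dioxaspiro[4.5]dec-7-en-8-yl carbonate | C=C(C)[C@H]1CC(OC(=O)OCC=C)=C(C)CC12OCCO2
F2 | step 5 | (7R,10R)-7-allyl-7-methyl-10-(prop-1-en-2-yl)-1,4-dioxaspiro[4.5]decan-8-one | C=C(C)[C@H]1CC(=O)[C@](C)(CC=C)CC12OCCO2
F3 | step 5 | 3-[(7R,10R)-7-methyl-8-oxo-10-(prop-1-en-2-yl)-1,4-dioxaspiro[4.5]decan-7-yl]propanal | C=C(C)[C@H]1CC(=O)[C@](C)(CCC=O)CC12OCCO2
F4 | step 5 | (7R,10R)-7-(3-hydroxypentyl)-7-methyl-10-(prop-1-en-2-yl)-1,4-dioxaspiro[4.5]decan-8-one | C=C(C)[C@H]1CC(=O)[C@](C)(CCC(O)CC)CC12OCCO2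
F5 | step 7 | (7R,8R,10R)-eudesma-4,11-diene-3,8-diol (C3 epimers) | C=C(C)[C@H]1CC2=C(C)C(O)CC[C@]2(C)C[C@H]1O
F6 | step 9 | (7R,8R,10R)-8-acetoxy-12-chloroeudesma-4,11(13)-dien-3-one | C=C(CCl)[C@H]1CC2=C(C)C(=O)CC[C@]2(C)C[C@H]1OC(C)=O
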